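The triketone ring (C1, C7, C8, C9, C10, C11; ring A) is not assembled at its final size: it is grown from an enantiopure cyclopentane-1,2,4-trione, on whose 1,3-dione precursor the quaternary carbon C7 can be fixed by desymmetrising reduction. The key step exploits that C9, with its acyl group, lies between two ring carbonyls (C8, C10): a diazoketone bearing the (R)-2-methylbutanoyl group inserts its carbon between the vicinal carbonyl carbons of the silyl-masked trione, so one 1,2-shift enlarges the ring by one atom and delivers the complete acyl-triketone. A manganese/copper radical cascade then closes rings B and C, and Markovnikov hydration finishes.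

Key step: step 7

Remark: target locants follow tricyclo[5.3.1.0^{1,5}]undecane (C1 ring-fusion bridgehead, C7 methyl-bearing bridgehead, C11 bridging carbonyl; ring B = C1, C5, C6, C7, C11; ring C = C1 to C5); enolised polycarbonyl compounds are drawn as one tautomer and descriptors refer to the tautomer drawn.

Step 1
Reactants: 1 2-methylcyclopentane-1,3-dione; 2 prenyl bromide (1-bromo-3-methylbut-2-ene)
Product: 3 2-methyl-2-(3-methylbut-2-en-1-yl)cyclopentane-1,3-dione
Conditions: 1 M NaOH (aq), rt
Reagents that add atoms: none
Why: C-alkylation of the cyclic 1,3-dione enolate in water, where solvation of the enolate oxygen favours SN2 attack through carbon on the allylic bromide; the product is achiral and no stereocentre is formed.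

Step 2
Reactants: 3 2-methyl-2-(3-methylbut-2-en-1-yl)cyclopentane-1,3-dione
Product: 4 (2R,3R)-3-hydroxy-2-methyl-2-(3-methylbut-2-en-1-yl)cyclopentan-1-one
Conditions: (S)-2-methyl-CBS-oxazaborolidine (20 mol %), catecholborane (1.3 equiv), toluene, −60 °C; MeOH quench, pH 7 work-up, chromatography
Reagents that add atoms: none
Why: Corey–Bakshi–Shibata reduction used as an enantiotopic-group-selective desymmetrisation: the (S)-catalyst should make the new carbinol R (quaternary carbon as the large group), and this hydride face is the less hindered methyl face at only one of the two carbonyls, which fixes the quaternary carbon as R with the hydroxyl cis to prenyl; catecholborane leaves the alkene untouched and the minor C2 epimer, a diastereomer, is removed by chromatography.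

Step 3
Reactants: 4 (2R,3R)-3-hydroxy-2-methyl-2-(3-methylbut-2-en-1-yl)cyclopentan-1-one
Product: 5 (2R,3R)-3,5-dihydroxy-2-methyl-2-(3-methylbut-2-en-1-yl)cyclopentan-1-one (both C5 epimers)
Conditions: NaHMDS (2.2 equiv), THF, −78 °C; 2-(phenylsulfonyl)-3-phenyloxaziridine (1.2 equiv), −78 °C; AcOH quench
Reagents that add atoms: 2-(phenylsulfonyl)-3-phenyloxaziridine (Davis oxaziridine), O=S(=O)(c1ccccc1)N1OC1c1ccccc1
Why: Davis enolate oxidation at C5, the only enolisable α-carbon, with an oxidant that does not epoxidise the prenyl alkene; the new carbinol centre is irrelevant because step 4 oxidises it, and the quaternary carbon is untouched as long as the alkoxide is kept at −78 °C.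

Step 4
Reactants: 5 (2R,3R)-3,5-dihydroxy-2-methyl-2-(3-methylbut-2-en-1-yl)cyclopentan-1-one (both C5 epimers)
Product: 6 (5R)-2-hydroxy-5-methyl-5-(3-methylbut-2-en-1-yl)cyclopent-2-ene-1,4-dione (enol of the 1,2,4-trione)
Conditions: Dess–Martin periodinane (2.5 equiv), CH2Cl2, rt
Reagents that add atoms: none
Why: Dess–Martin oxidation of both secondary alcohols (β-hydroxy ketone and α-hydroxy ketone) should give the 1,2,4-trione, which settles as the 2-hydroxy-enedione tautomer; the quaternary carbon is non-enolisable and keeps its configuration.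

Step 5
Reactants: 6 (5R)-2-hydroxy-5-methyl-5-(3-methylbut-2-en-1-yl)cyclopent-2-ene-1,4-dione; 7 prenyl acetate (3-methylbut-2-en-1-yl acetate)
Product: 8 (5R)-2-hydroxy-5-methyl-3,5-bis(3-methylbut-2-en-1-yl)cyclopent-2-ene-1,4-dione
Conditions: Pd(PPh3)4 (5 mol %), Et3N (1.1 equiv), THF, 40 °C
Reagents that add atoms: none
Why: Tsuji–Trost allylation in which the acidic enol, as its ammonium enolate, attacks the π-prenyl complex of palladium at the unsubstituted terminus through C3, its only nucleophilic carbon, O-allylation being reversible under zerovalent palladium; no stereocentre is formed.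

Step 6
Reactants: 9 (R)-2-methylbutanoic acid
Product: 11 (3R)-1-diazo-3-methylpentan-2-one, via acid chloride 10 (not isolated)
Conditions: (COCl)2, cat. DMF, CH2Cl2, 0 °C to rt, concentrate; CH2N2 (2.5 equiv), Et2O, 0 °C
Reagents that add atoms: diazomethane, C=[N+]=[N-]
Why: Acid chloride formation followed by acylation of diazomethane (first stage of the Arndt–Eistert sequence), the excess diazomethane taking up HCl; no base is present, so the α-stereocentre should be retained.

Step 7
Reactants: 8 (5R)-2-hydroxy-5-methyl-3,5-bis(3-methylbut-2-en-1-yl)cyclopent-2-ene-1,4-dione; 11 (3R)-1-diazo-3-methylpentan-2-one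
Product: 14 (6S)-3,5-dihydroxy-6-methyl-4-[(2R)-2-methylbutanoyl]-2,6-bis(3-methylbut-2-en-1-yl)cyclohexa-2,4-dien-1-one, via silyl enol ether 12 (not isolated), via silylated triketone 13 (not isolated)
Conditions: (Me3Si)2NH, cat. Me3SiCl, CH2Cl2, rt, evaporate; 11 (1.3 equiv), Sc(OTf)3 (10 mol %), CH2Cl2, −20 °C to rt; 1 M HCl, THF
Reagents that add atoms: none
Why: Proposed new method: the diazo carbon of 11 adds to the scandium-activated C1 carbonyl of 12 (the one ketone of the masked vicinal dicarbonyl that is not part of the vinylogous silyl ester), and the β-oxido diazonium collapses by 1,2-shift of the electron-rich, silyloxy-bearing sp2 carbon C2 with loss of N2, so that the diazo carbon with its acyl group ends up between the two formerly vicinal carbonyl carbons and the five-membered ring becomes the six-membered 2-acyl-1,3-dione. The closest known reactions are the Lewis acid-promoted Tiffeneau–Demjanov-type (Büchner–Curtius–Schlotterbeck) homologation of cyclic ketones with α-diazo carbonyl compounds and the ring enlargement of cyclic 1,2-diketones by diazo compounds with acyl migration. No ring is closed by cyclisation; ring A arises solely by this one-carbon ring enlargement. No stereocentre is formed (the inserted carbon is enolised) and the quaternary carbon is not touched, so its configuration is carried over. The step needs site selectivity (C1 over the deactivated vinylogous ester carbonyl C4), migration selectivity (alkenyl carbon over the acyl-substituted quaternary alkyl carbon) and suppression of O-alkylation by the diazoketone; the temporary silyl ether serves the last by removing the acidic enol proton and should serve the second by making the migrating carbon electron-rich.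

Step 8
Reactants: 14 (6S)-3,5-dihydroxy-6-methyl-4-[(2R)-2-methylbutanoyl]-2,6-bis(3-methylbut-2-en-1-yl)cyclohexa-2,4-dien-1-one
Product: 15 (1S,3R,5S,7S)-8-hydroxy-4,4,7-trimethyl-9-[(2R)-2-methylbutanoyl]-3-(prop-1-en-2-yl)tricyclo[5.3.1.0^{1,5}]undec-8-ene-10,11-dione
Conditions: Mn(OAc)3·2H2O (2.2 equiv), Cu(OAc)2·H2O (1 equiv), AcOH, rt; chromatographic removal of the C3 epimer
Reagents that add atoms: none
Why: Oxidative free-radical cyclisation in which the enolate of trivalent manganese gives the α,α-dicarbonyl radical at the prenyl-bearing ring carbon, which closes 5-exo onto the prenyl group of the quaternary carbon (on that group's face, so C7 fixes C1 and ring B), the tertiary radical then closes 5-exo onto the second prenyl group (only the exo radical, syn to C11, can reach it, fixing C5 and ring C) and divalent copper converts the last tertiary radical into the isopropenyl group; C3 is formed with little facial bias, so its epimer is expected alongside.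

Step 9
Reactants: 15 (1S,3R,5S,7S)-8-hydroxy-4,4,7-trimethyl-9-[(2R)-2-methylbutanoyl]-3-(prop-1-en-2-yl)tricyclo[5.3.1.0^{1,5}]undec-8-ene-10,11-dione
Product: 16 (1S,3S,5S,7S)-8-hydroxy-3-(2-hydroxypropan-2-yl)-4,4,7-trimethyl-9-[(2R)-2-methylbutanoyl]tricyclo[5.3.1.0^{1,5}]undec-8-ene-10,11-dione (target, CNP0207052.1)
Conditions: Co(acac)2 (20 mol %), PhSiH3 (2 equiv), O2 (1 atm), THF/iPrOH, rt
Reagents that add atoms: dioxygen, O=O
Why: Mukaiyama hydration, in which a cobalt hydride transfers a hydrogen atom to the terminal alkene carbon and the tertiary radical is trapped by O2 and reduced to the Markovnikov alcohol, the tetrasubstituted enol double bond being inert; no stereocentre is formed or touched (the C3 descriptor changes from R to S only through ligand priority).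

Compound list
1 | 2-methylcyclopentane-1,3-dione | CC1C(=O)CCC1=O | starting material
2 | prenyl bromide (1-bromo-3-methylbut-2-ene) | CC(C)=CCBr | starting material
3 | 2-methyl-2-(3-methylbut-2-en-1-yl)cyclopentane-1,3-dione | CC(C)=CCC1(C)C(=O)CCC1=O | intermediate
4 | (2R,3R)-3-hydroxy-2-methyl-2-(3-methylbut-2-en-1-yl)cyclopentan-1-one | O=C1CC[C@@H](O)[C@@]1(C)CC=C(C)C | intermediate
5 | (2R,3R)-3,5-dihydroxy-2-methyl-2-(3-methylbut-2-en-1-yl)cyclopentan-1-one (both C5 epimers) | O=C1C(O)C[C@@H](O)[C@@]1(C)CC=C(C)C | intermediate
6 | (5R)-2-hydroxy-5-methyl-5-(3-methylbut-2-en-1-yl)cyclopent-2-ene-1,4-dione (enol of the (3R)-1,2,4-trione) | O=C1C=C(O)C(=O)[C@]1(C)CC=C(C)C | intermediate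
7 | prenyl acetate (3-methylbut-2-en-1-yl acetate) | CC(=O)OCC=C(C)C | starting material
8 | (5R)-2-hydroxy-5-methyl-3,5-bis(3-methylbut-2-en-1-yl)cyclopent-2-ene-1,4-dione | CC(C)=CCC1=C(O)C(=O)[C@](C)(CC=C(C)C)C1=O | intermediate
9 | (R)-2-methylbutanoic acid | CC[C@@H](C)C(=O)O | starting material
10 | (R)-2-methylbutanoyl chloride | CC[C@@H](C)C(=O)Cl | intermediate
11 | (3R)-1-diazo-3-methylpentan-2-one | CC[C@@H](C)C(=O)C=[N+]=[N-] | intermediate
12 | (5R)-5-methyl-3,5-bis(3-methylbut-2-en-1-yl)-2-(trimethylsilyloxy)cyclopent-2-ene-1,4-dione | CC(C)=CCC1=C(O[Si](C)(C)C)C(=O)[C@](C)(CC=C(C)C)C1=O | intermediate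
13 | (4S)-4-methyl-6-[(2R)-2-methylbutanoyl]-2,4-bis(3-methylbut-2-en-1-yl)-1-(trimethylsilyloxy)cyclohex-1-ene-3,5-dione (C6 unassigned, enolisable) | CC[C@@H](C)C(=O)C1C(=O)[C@](C)(CC=C(C)C)C(=O)C(CC=C(C)C)=C1O[Si](C)(C)C | intermediate
14 | (6S)-3,5-dihydroxy-6-methyl-4-[(2R)-2-methylbutanoyl]-2,6-bis(3-methylbut-2-en-1-yl)cyclohexa-2,4-dien-1-one | CC[C@@H](C)C(=O)C1=C(O)[C@](C)(CC=C(C)C)C(=O)C(CC=C(C)C)=C1O | intermediate
15 | (1S,3R,5S,7S)-8-hydroxy-4,4,7-trimethyl-9-[(2R)-2-methylbutanoyl]-3-(prop-1-en-2-yl)tricyclo[5.3.1.0^{1,5}]undec-8-ene-10,11-dione | CC[C@@H](C)C(=O)C1=C(O)[C@]2(C)C[C@H]3C(C)(C)[C@@H](C(C)=C)C[C@@]3(C1=O)C2=O | intermediate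
16 | (1S,3S,5S,7S)-8-hydroxy-3-(2-hydroxypropan-2-yl)-4,4,7-trimethyl-9-[(2R)-2-methylbutanoyl]tricyclo[5.3.1.0^{1,5}]undec-8-ene-10,11-dione | CC[C@@H](C)C(=O)C1=C(O)[C@]2(C)C[C@H]3C(C)(C)[C@@H](C(C)(C)O)C[C@@]3(C1=O)C2=O | target

Total step count: 9. Longest linear sequence: 8 steps (1 → 3 → 4 → 5 → 6 → 8 → 14 → 15 → 16); step 6 is a one-step side branch.

Steps most likely to fail

Step 7 (Proposed new method). The betaine may collapse by shift of the quaternary alkyl carbon instead of the alkenyl carbon, close to an epoxide, or the silyl group may be lost early so that the diazoketone alkylates the enol oxygen. The fallback separates addition from rearrangement with known chemistry and sets out from 8. Silylation (TBSCl, imidazole, DMF) should give the tert-butyldimethylsilyl enol ether F1. The lithium derivative of 11 (LDA, THF, −78 °C) is then added to the C1 ketone of F1 in an aldol-type addition to give the α-diazo-β-hydroxy ketone F2. Rh2(OAc)4 (1 mol %, CH2Cl2, rt) should release N2 and induce the 1,2-shift of the silyloxyalkenyl carbon, which migrates far better than alkyl at a rhodium carbenoid, to give the silyl ether F3 of the ring-enlarged triketone. Aqueous HF in MeCN removes the silyl group and the route is rejoined at 14.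

Step 8. Divalent copper may oxidise the first tertiary radical before the second ring closure, excess trivalent manganese may oxidise the product enol further, and the second 5-exo closure has poor facial selectivity at C3. The fallback replaces the oxidative cascade by a redox-neutral halogen-atom-transfer cascade and sets out from 14. N-Bromosuccinimide (CH2Cl2, 0 °C) should brominate the prenyl-bearing ring carbon, the site at which such dearomatised acylphloroglucinols take electrophiles, to give the bromo triketone F4. CuBr (5 mol %) and tris(2-pyridylmethyl)amine in toluene at 60 °C should then run the same two 5-exo closures as an atom-transfer radical cyclisation, with no stoichiometric oxidant to intercept the intermediate radical, and end at the tertiary bromide F5. Solvolysis (AgOTf, acetone/H2O) gives 16 directly, so the route is rejoined at 16 and step 9 is not needed. The facial bias at C3 is intrinsic to this closure in either variant, and the epimers are separated at the stage of F5 or 16.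

Step 3. The sodium alkoxide of the β-hydroxy ketone may open by retro-aldol reaction, which would erode the configuration of the quaternary carbon, and the α-hydroxy ketone may be over-oxidised. The fallback avoids any metal alkoxide by a Rubottom oxidation and sets out from 4. TMSOTf and Et3N (CH2Cl2, 0 °C) should give the bis-silyl compound F6 (silyl ether and silyl enol ether) by soft enolisation. Dimethyldioxirane (1.0 equiv, acetone/CH2Cl2, −78 °C) should epoxidise the far more electron-rich silyl enol ether before the prenyl alkene, and silyl migration gives the α-silyloxy ketone F7. HCl in MeOH removes both silyl groups and the route is rejoined at 5.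

Further compounds
F1 | step 7 | (5R)-2-(tert-butyldimethylsilyloxy)-5-methyl-3,5-bis(3-methylbut-2-en-1-yl)cyclopent-2-ene-1,4-dione | CC(C)=CCC1=C(O[Si](C)(C)C(C)(C)C)C(=O)[C@](C)(CC=C(C)C)C1=O
F2 | step 7 | α-diazo-β-hydroxy ketone from addition of lithiated 11 to C1 of F1 (carbinol centre unassigned) | CC[C@@H](C)C(=O)C(=[N+]=[N-])C1(O)C(O[Si](C)(C)C(C)(C)C)=C(CC=C(C)C)C(=O)[C@@]1(C)CC=C(C)C
F3 | step 7 | tert-butyldimethylsilyl analogue of 13 | CC[C@@H](C)C(=O)C1C(=O)[C@](C)(CC=C(C)C)C(=O)C(CC=C(C)C)=C1O[Si](C)(C)C(C)(C)C
F4 | step 8 | bromo triketone: 14 brominated at the prenyl-bearing ring carbon (that centre unassigned) | CC[C@@H](C)C(=O)C1=C(O)[C@](C)(CC=C(C)C)C(=O)C(Br)(CC=C(C)C)C1=O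
F5 | step 8 | tertiary bromide: 16 with bromine in place of the side-chain hydroxyl | CC[C@@H](C)C(=O)C1=C(O)[C@]2(C)C[C@H]3C(C)(C)[C@@H](C(C)(C)Br)C[C@@]3(C1=O)C2=O
F6 | step 3 | bis(trimethylsilyl) derivative of 4 (silyl ether and silyl enol ether) | C[Si](C)(C)OC1=CC[C@@H](O[Si](C)(C)C)[C@@]1(C)CC=C(C)C
F7 | step 3 | bis(trimethylsilyl) ether of 5 | O=C1C(O[Si](C)(C)C)C[C@@H](O[Si](C)(C)C)[C@@]1(C)CC=C(C)C
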